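**Retrosynthetic overview** (carotenoid numbering: ring C1–C6, chain from C7)
1. The last bond is C11=C12, made by Wittig reaction of the ring C15 phosphonium salt 21 with the C25 polyene aldehyde 27; 27 comes from the ψ-end C15 salt 24 and the C10 dialdehyde 25.
2. Salt 21 comes from vinyl carbinol 20, which is made from ring alkyne 16 and methyl vinyl ketone by acetylide addition and LiAlH4 trans-reduction (7E).
3. The cyclohexene ring is built by one-carbon ring expansion of a cyclopentene: its dibromocarbene adduct 10 (a 6,6-dibromobicyclo[3.1.0]hexane) is opened by silver to a 2-bromocyclohexenyl cation, which the neighbouring C3 carbamate traps at C4.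
4. Enabling feature: C4–C5–C6 of the ring is an allyl unit (allylic C4–OH beside the tetrasubstituted C5=C6 alkene), so the methyl-bearing C5 can be inserted as a carbene carbon into a cyclopentene C4=C6 bond; the cis C3–O/C4–O pair lets the C3 oxygen function deliver the C4 oxygen on its own face.
5. Ring order: purchased cyclopentenone ring (C1, C2, C3, C4, C6) → bicyclo[3.1.0]hexane → cyclohexene (the only ring of the target); C3 is set by Corey–Bakshi–Shibata reduction and C4 by the key step.

Key step: step 6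

Assumption: pseudoionone 22 is taken as its (3E,5E) isomer, the main component of the commercial material; any 5Z material is expected to be removed when salt 24 is crystallised.

**Route**

Step 1
Reactants: 1 3-ethoxycyclopent-2-en-1-one
Product: 3 3-ethoxy-5,5-dimethylcyclopent-2-en-1-one, via 3-ethoxy-5-methylcyclopent-2-en-1-one 2 (not isolated)
Conditions: LiN(iPr)2, THF, −78 °C, then MeI, −78 → 0 °C; repeated once in the same flask (LiN(iPr)2, −78 °C; MeI, → rt)
Reagents that add atoms: iodomethane, CI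
Why: Kinetic deprotonation of the vinylogous ester takes place at the α'-carbon and not at the γ-carbon, so two successive enolate alkylations (α'-alkylation of a 3-alkoxyenone) should place the gem-dimethyl group next to the carbonyl.

Step 2
Reactants: 3 3-ethoxy-5,5-dimethylcyclopent-2-en-1-one; 4 ethynyltri(propan-2-yl)silane
Product: 7 4,4-dimethyl-3-[(triisopropylsilyl)ethynyl]cyclopent-2-en-1-one, via lithium (triisopropylsilyl)acetylide 5 (not isolated), via lithium alkoxide adduct 6 (not isolated)
Conditions: 4, n-BuLi, THF, −78 °C; add 3, −78 → 0 °C; then 1 M HCl, rt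
Reagents that add atoms: water, O
Why: Stork–Danheiser alkylative carbonyl transposition, in which the small linear acetylide should add 1,2 to the hindered vinylogous ester carbonyl and aqueous acid then hydrolyses the enol ether and eliminates the tertiary hydroxyl to give the transposed enone.

Step 3
Reactants: 7 4,4-dimethyl-3-[(triisopropylsilyl)ethynyl]cyclopent-2-en-1-one
Product: 8 (1R)-4,4-dimethyl-3-[(triisopropylsilyl)ethynyl]cyclopent-2-en-1-ol
Conditions: (S)-1-methyl-3,3-diphenyl-tetrahydro-1H,3H-pyrrolo[1,2-c][1,3,2]oxazaborole (20 mol %), catecholborane, toluene, −78 °C; MeOH quench, aq. NaOH wash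
Reagents that add atoms: none
Why: Corey–Bakshi–Shibata reduction, in which the alkenyl side of the enone acts as the large group, so the (S)-oxazaborolidine should give the (1R)-allylic alcohol (the later C3), while catecholborane at low temperature should spare the silylalkyne.

Step 4
Reactants: 8 (1R)-4,4-dimethyl-3-[(triisopropylsilyl)ethynyl]cyclopent-2-en-1-ol
Product: 9 (1R)-4,4-dimethyl-3-[(triisopropylsilyl)ethynyl]cyclopent-2-en-1-yl dimethylcarbamate
Conditions: NaH, THF, 0 °C; Me2NCOCl, 0 °C → rt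
Reagents that add atoms: dimethylcarbamoyl chloride, CN(C)C(Cl)=O
Why: O-Carbamoylation of the sodium alkoxide is a routine acylation that installs a base-stable group able to serve later as an internal oxygen nucleophile and leaves the stereocentre untouched.

Step 5
Reactants: 9 (1R)-4,4-dimethyl-3-[(triisopropylsilyl)ethynyl]cyclopent-2-en-1-yl dimethylcarbamate
Product: 10 (1R,2R,5S)-6,6-dibromo-4,4-dimethyl-5-[(triisopropylsilyl)ethynyl]bicyclo[3.1.0]hexan-2-yl dimethylcarbamate (cyclopropane on the face opposite to the carbamate)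
Conditions: CHBr3, 50% aq. NaOH, BnEt3NCl (cat.), CH2Cl2, 0 °C → rt, vigorous stirring; crude product kept at or below rt and used directly
Reagents that add atoms: bromoform, BrC(Br)Br
Why: Phase-transfer dibromocarbene addition (dihalocyclopropanation) is selective for the alkene of a conjugated enyne and tolerates the carbamate and the hindered silylalkyne; the carbene should approach mainly anti to the carbamate, but either face serves because both adducts carry one endo bromine and lead to the same cation.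

Step 6
Reactants: 10 (1R,2R,5S)-6,6-dibromo-4,4-dimethyl-5-[(triisopropylsilyl)ethynyl]bicyclo[3.1.0]hexan-2-yl dimethylcarbamate
Product: 13 (3aR,7aR)-7-bromo-5,5-dimethyl-6-[(triisopropylsilyl)ethynyl]-3a,4,5,7a-tetrahydro-1,3-benzodioxol-2-one (cis-fused cyclic carbonate), via 2-bromoallyl cation triflate 11 (not isolated), via dioxolan-2-iminium triflate 12 (not isolated)
Conditions: AgOSO2CF3 (1.5 equiv), CH2Cl2/MeNO2, 0 °C → rt, dark; then H2O, rt; aq. NaHCO3 wash
Reagents that add atoms: water, O
Why: Proposed new method: monovalent silver abstracts the endo bromide and the cyclopropyl cation opens in a disrotatory two-electron electrocyclic step that breaks the C4–C6 fusion bond, so the five-membered ring becomes a six-membered 2-bromoallyl cation (C4–C5–C6), a one-carbon ring expansion that is known with external nucleophiles (silver-promoted opening of 6,6-dibromobicyclo[3.1.0]hexanes to 2-bromocyclohex-2-enyl esters and ethers); the new element is capture of the cation at C4 by the carbonyl oxygen of the vicinal carbamate in a 5-exo closure, as carbamates and carbonates do towards iodonium ions in halocyclisations, to give a 2-iminio-1,3-dioxolane that weakly acidic water hydrolyses at the iminium carbon to the cyclic carbonate. The dioxolane can only be cis-fused, so the C3 centre from step 3 controls the new C4 centre and gives the cis-diol relationship whichever face the cyclopropane occupied. Regioselectivity is secured by the tether, which reaches C4 but not C6, and the same operation sets the tetrasubstituted C5=C6 alkene, a C5 bromide for the later methyl group and the C6 alkyne in their final places. Elimination is not open to the cation because C6 is flanked by a quaternary carbon and an alkyne that carry no β-hydrogen, and triflate is too poor a nucleophile to compete.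

Step 7
Reactants: 13 (3aR,7aR)-7-bromo-5,5-dimethyl-6-[(triisopropylsilyl)ethynyl]-3a,4,5,7a-tetrahydro-1,3-benzodioxol-2-one
Product: 15 (1R,2S)-3,5,5-trimethyl-4-[(triisopropylsilyl)ethynyl]cyclohex-3-ene-1,2-diol, via bromo diol 14 (not isolated)
Conditions: K2CO3, 1,4-dioxane/H2O, 50 °C; then trimethylboroxine, PdCl2(dppf) (5 mol %), 90 °C
Reagents that add atoms: trimethylboroxine, CB1OB(C)OB(C)O1
Why: Carbonate hydrolysis first removes the allylic leaving group so that zerovalent palladium cannot ionise it, and Suzuki–Miyaura coupling of the alkenyl bromide with the methylboron reagent then installs the C5 methyl group without touching the stereocentres.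

Step 8
Reactants: 15 (1R,2S)-3,5,5-trimethyl-4-[(triisopropylsilyl)ethynyl]cyclohex-3-ene-1,2-diol
Product: 16 (1R,2S)-4-ethynyl-3,5,5-trimethylcyclohex-3-ene-1,2-diol
Conditions: Bu4NF, THF, 0 °C → rt
Reagents that add atoms: none
Why: Fluoride-induced protodesilylation of an alkynylsilane is routine and leaves the diol and the enyne unchanged.

Step 9
Reactants: 16 (1R,2S)-4-ethynyl-3,5,5-trimethylcyclohex-3-ene-1,2-diol; 17 but-3-en-2-one (methyl vinyl ketone)
Product: 19 (1R,2S)-4-(3-hydroxy-3-methylpent-4-en-1-yn-1-yl)-3,5,5-trimethylcyclohex-3-ene-1,2-diol (both epimers at the side-chain carbinol), via tris(bromomagnesium) acetylide 18 (not isolated)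
Conditions: EtMgBr (3.3 equiv), THF, 0 → 40 °C; then 17, −30 → 0 °C; aq. NH4Cl
Reagents that add atoms: none
Why: Deprotonation of both hydroxyls and the alkyne gives a magnesium acetylide that should add 1,2 to the ketone (alkynyl Grignard addition); the new carbinol centre forms as both epimers, which is of no consequence because it is removed in step 11.

Step 10
Reactants: 19 (1R,2S)-4-(3-hydroxy-3-methylpent-4-en-1-yn-1-yl)-3,5,5-trimethylcyclohex-3-ene-1,2-diol
Product: 20 (1R,2S)-4-[(1E)-3-hydroxy-3-methylpenta-1,4-dien-1-yl]-3,5,5-trimethylcyclohex-3-ene-1,2-diol (both epimers at the side-chain carbinol)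
Conditions: LiAlH4 (excess), THF, 0 → 50 °C; aq. NaOH work-up
Reagents that add atoms: none
Why: Hydroxyl-directed trans-hydroalumination of a propargylic alcohol by LiAlH4 should give the (E)-allylic alcohol and so set the 7E geometry.

Step 11
Reactants: 20 (1R,2S)-4-[(1E)-3-hydroxy-3-methylpenta-1,4-dien-1-yl]-3,5,5-trimethylcyclohex-3-ene-1,2-diol
Product: 21 {(2E,4E)-5-[(3S,4R)-3,4-dihydroxy-2,6,6-trimethylcyclohex-1-en-1-yl]-3-methylpenta-2,4-dien-1-yl}triphenylphosphonium bromide
Conditions: PPh3·HBr (1.05 equiv), MeOH/CH2Cl2, 0 °C → rt; crystallisation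
Reagents that add atoms: triphenylphosphine hydrobromide, [Br-].c1ccc(cc1)[PH+](c1ccccc1)c1ccccc1
Why: The tertiary bis-allylic alcohol ionises under mild acid to a pentadienyl cation that triphenylphosphine traps at the unhindered primary terminus (SN1' phosphonium salt formation from a vinyl carbinol), which should give mainly the 9E salt, purified by crystallisation.

Step 12
Reactants: 22 (3E,5E)-6,10-dimethylundeca-3,5,9-trien-2-one (pseudoionone)
Product: 23 (4E,6E)-3,7,11-trimethyldodeca-1,4,6,10-tetraen-3-ol (racemic)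
Conditions: CH2=CHMgBr, THF, −20 → 0 °C; aq. NH4Cl
Reagents that add atoms: vinylmagnesium bromide, C=C[Mg]Br
Why: 1,2-Addition of a vinyl Grignard reagent to the dienone carbonyl gives the tertiary vinyl carbinol, whose racemic centre is lost in the next step.

Step 13
Reactants: 23 (4E,6E)-3,7,11-trimethyldodeca-1,4,6,10-tetraen-3-ol
Product: 24 [(2E,4E,6E)-3,7,11-trimethyldodeca-2,4,6,10-tetraen-1-yl]triphenylphosphonium bromide
Conditions: PPh3·HBr, MeOH, rt; crystallisation
Reagents that add atoms: triphenylphosphine hydrobromide, [Br-].c1ccc(cc1)[PH+](c1ccccc1)c1ccccc1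
Why: Acid-mediated SN1' phosphonium salt formation from the vinyl carbinol should give the primary allylic salt, the 2E isomer being isolated by crystallisation.

Step 14
Reactants: 24 [(2E,4E,6E)-3,7,11-trimethyldodeca-2,4,6,10-tetraen-1-yl]triphenylphosphonium bromide; 25 (2E,4E,6E)-2,7-dimethylocta-2,4,6-trienedial
Product: 27 (2E,4E,6E,8E,10E,12E,14E)-2,7,11,15,19-pentamethylicosa-2,4,6,8,10,12,14,18-octaenal, via phosphorus ylide 26 (not isolated)
Conditions: NaOMe, MeOH/CH2Cl2, 0 °C, slow addition of 24 and base to 25 (3 equiv), → rt; then reflux in n-heptane (Z → E)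
Reagents that add atoms: none
Why: Wittig olefination of the allylic ylide with an excess of the symmetrical dialdehyde should stop after one condensation because the product aldehyde is more conjugated and less electrophilic, and heating should equilibrate the new double bond to E.

Step 15
Reactants: 21 {(2E,4E)-5-[(3S,4R)-3,4-dihydroxy-2,6,6-trimethylcyclohex-1-en-1-yl]-3-methylpenta-2,4-dien-1-yl}triphenylphosphonium bromide; 27 (2E,4E,6E,8E,10E,12E,14E)-2,7,11,15,19-pentamethylicosa-2,4,6,8,10,12,14,18-octaenal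
Product: 29 (3R,4S)-β,ψ-carotene-3,4-diol (all-E), via phosphorus ylide 28 (not isolated)
Conditions: NaOMe (1.2 equiv), MeOH/CH2Cl2, 0 °C → rt, argon, dark; then reflux in EtOH (Z → E), crystallisation
Reagents that add atoms: none
Why: Wittig olefination forms the C11=C12 bond and tolerates the free diol because the ylide carbon is far more acidic than the hydroxyls; thermal equilibration should give the all-E polyene, and the ring stereocentres are not affected.

**Compound list**
1 | 3-ethoxycyclopent-2-en-1-one | CCOC1=CC(=O)CC1 | starting material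
2 | 3-ethoxy-5-methylcyclopent-2-en-1-one (racemic) | CCOC1=CC(=O)C(C)C1 | intermediate (not isolated)
3 | 3-ethoxy-5,5-dimethylcyclopent-2-en-1-one | CCOC1=CC(=O)C(C)(C)C1 | intermediate
4 | ethynyltri(propan-2-yl)silane | C#C[Si](C(C)C)(C(C)C)C(C)C | starting material
5 | lithium (triisopropylsilyl)acetylide | [Li]C#C[Si](C(C)C)(C(C)C)C(C)C | intermediate (not isolated)
6 | lithium 3-ethoxy-5,5-dimethyl-1-[(triisopropylsilyl)ethynyl]cyclopent-2-en-1-olate (racemic) | [Li]OC1(C#C[Si](C(C)C)(C(C)C)C(C)C)C=C(OCC)CC1(C)C | intermediate (not isolated)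
7 | 4,4-dimethyl-3-[(triisopropylsilyl)ethynyl]cyclopent-2-en-1-one | CC(C)[Si](C(C)C)(C(C)C)C#CC1=CC(=O)CC1(C)C | intermediate
8 | (1R)-4,4-dimethyl-3-[(triisopropylsilyl)ethynyl]cyclopent-2-en-1-ol | CC(C)[Si](C(C)C)(C(C)C)C#CC1=C[C@H](O)CC1(C)C | intermediate
9 | (1R)-4,4-dimethyl-3-[(triisopropylsilyl)ethynyl]cyclopent-2-en-1-yl dimethylcarbamate | CC(C)[Si](C(C)C)(C(C)C)C#CC1=C[C@H](OC(=O)N(C)C)CC1(C)C | intermediate
10 | (1R,2R,5S)-6,6-dibromo-4,4-dimethyl-5-[(triisopropylsilyl)ethynyl]bicyclo[3.1.0]hexan-2-yl dimethylcarbamate (cyclopropane anti to the carbamate) | CC(C)[Si](C(C)C)(C(C)C)C#C[C@@]12C(C)(C)C[C@@H](OC(=O)N(C)C)[C@@H]1C2(Br)Br | intermediate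
11 | (6S)-2-bromo-6-[(dimethylcarbamoyl)oxy]-4,4-dimethyl-3-[(triisopropylsilyl)ethynyl]cyclohex-2-en-1-ylium triflate | CC(C)[Si](C(C)C)(C(C)C)C#CC1=C(Br)[CH+][C@H](OC(=O)N(C)C)CC1(C)C.[O-]S(=O)(=O)C(F)(F)F | intermediate (not isolated)
12 | N-{(3aR,7aR)-7-bromo-5,5-dimethyl-6-[(triisopropylsilyl)ethynyl]-3a,4,5,7a-tetrahydro-1,3-benzodioxol-2-ylidene}-N-methylmethanaminium triflate (cis-fused) | CC(C)[Si](C(C)C)(C(C)C)C#CC1=C(Br)[C@H](O2)[C@H](OC2=[N+](C)C)CC1(C)C.[O-]S(=O)(=O)C(F)(F)F | intermediate (not isolated)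
13 | (3aR,7aR)-7-bromo-5,5-dimethyl-6-[(triisopropylsilyl)ethynyl]-3a,4,5,7a-tetrahydro-1,3-benzodioxol-2-one (cis-fused) | CC(C)[Si](C(C)C)(C(C)C)C#CC1=C(Br)[C@H](O2)[C@H](OC2=O)CC1(C)C | intermediate
14 | (1R,2R)-3-bromo-5,5-dimethyl-4-[(triisopropylsilyl)ethynyl]cyclohex-3-ene-1,2-diol (cis) | CC(C)[Si](C(C)C)(C(C)C)C#CC1=C(Br)[C@H](O)[C@H](O)CC1(C)C | intermediate (not isolated)
15 | (1R,2S)-3,5,5-trimethyl-4-[(triisopropylsilyl)ethynyl]cyclohex-3-ene-1,2-diol (cis) | CC(C)[Si](C(C)C)(C(C)C)C#CC1=C(C)[C@H](O)[C@H](O)CC1(C)C | intermediate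
16 | (1R,2S)-4-ethynyl-3,5,5-trimethylcyclohex-3-ene-1,2-diol | C#CC1=C(C)[C@H](O)[C@H](O)CC1(C)C | intermediate
17 | but-3-en-2-one | CC(=O)C=C | starting material
18 | tris(bromomagnesium) derivative of 16 (acetylide and both alkoxides) | Br[Mg]C#CC1=C(C)[C@H](O[Mg]Br)[C@H](O[Mg]Br)CC1(C)C | intermediate (not isolated)
19 | (1R,2S)-4-(3-hydroxy-3-methylpent-4-en-1-yn-1-yl)-3,5,5-trimethylcyclohex-3-ene-1,2-diol (both side-chain epimers) | C=CC(C)(O)C#CC1=C(C)[C@H](O)[C@H](O)CC1(C)C | intermediate
20 | (1R,2S)-4-[(1E)-3-hydroxy-3-methylpenta-1,4-dien-1-yl]-3,5,5-trimethylcyclohex-3-ene-1,2-diol (both side-chain epimers) | C=CC(C)(O)/C=C/C1=C(C)[C@H](O)[C@H](O)CC1(C)C | intermediate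
21 | {(2E,4E)-5-[(3S,4R)-3,4-dihydroxy-2,6,6-trimethylcyclohex-1-en-1-yl]-3-methylpenta-2,4-dien-1-yl}triphenylphosphonium bromide | [Br-].c1ccccc1[P+](c1ccccc1)(c1ccccc1)C/C=C(C)/C=C/C1=C(C)[C@H](O)[C@H](O)CC1(C)C | intermediate
22 | (3E,5E)-6,10-dimethylundeca-3,5,9-trien-2-one | CC(=O)/C=C/C=C(C)/CCC=C(C)C | starting material
23 | (4E,6E)-3,7,11-trimethyldodeca-1,4,6,10-tetraen-3-ol (racemic) | C=CC(C)(O)/C=C/C=C(C)/CCC=C(C)C | intermediate
24 | [(2E,4E,6E)-3,7,11-trimethyldodeca-2,4,6,10-tetraen-1-yl]triphenylphosphonium bromide | [Br-].CC(C)=CCC/C(C)=C/C=C/C(C)=C/C[P+](c1ccccc1)(c1ccccc1)c1ccccc1 | intermediate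
25 | (2E,4E,6E)-2,7-dimethylocta-2,4,6-trienedial | O=C/C(C)=C/C=C/C=C(C)/C=O | starting material
26 | [(2E,4E,6E)-3,7,11-trimethyldodeca-2,4,6,10-tetraen-1-ylidene]triphenylphosphorane | CC(C)=CCC/C(C)=C/C=C/C(C)=C/C=P(c1ccccc1)(c1ccccc1)c1ccccc1 | intermediate (not isolated)
27 | (2E,4E,6E,8E,10E,12E,14E)-2,7,11,15,19-pentamethylicosa-2,4,6,8,10,12,14,18-octaenal | CC(C)=CCC/C(C)=C/C=C/C(C)=C/C=C/C(C)=C/C=C/C=C(C)/C=O | intermediate
28 | ylide of 21, {(2E,4E)-5-[(3S,4R)-3,4-dihydroxy-2,6,6-trimethylcyclohex-1-en-1-yl]-3-methylpenta-2,4-dien-1-ylidene}triphenylphosphorane | c1ccccc1P(c1ccccc1)(c1ccccc1)=C/C=C(C)/C=C/C1=C(C)[C@H](O)[C@H](O)CC1(C)C | intermediate (not isolated)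
29 | (3R,4S)-β,ψ-carotene-3,4-diol (all-E, cis-diol) | CC(C)=CCC/C(C)=C/C=C/C(C)=C/C=C/C(C)=C/C=C/C=C(C)/C=C/C=C(C)/C=C/C1=C(C)[C@H](O)[C@H](O)CC1(C)C | target

**Count**
Total steps: 15. Longest linear sequence: 12 (steps 1–11, then step 15); the polyene arm is steps 12–14.

**Steps most likely to fail**

Step 6 (proposed new method). What may go wrong: capture of the allyl cation by the carbamate oxygen may be outrun by attack of an external nucleophile at C4 or C6, by return of bromide or by attack at the alkyne terminus, or the iminium intermediate may be opened at C4 instead of being hydrolysed at carbon, which would erode the cis relationship. The fallback uses known chemistry only, sets out from 8 and comes back at 14. Alcohol 8 is silylated (t-BuMe2SiCl, imidazole, DMF) to tert-butyl{[(1R)-4,4-dimethyl-3-[(triisopropylsilyl)ethynyl]cyclopent-2-en-1-yl]oxy}dimethylsilane F1. Dibromocarbene addition as in step 5 gives the dibromocyclopropane silyl ether F2. Silver-promoted electrocyclic ring opening with external water (AgClO4, acetone/H2O, CaCO3) should give the trans bromo alcohol F3, water entering anti to the silyloxy group. Mitsunobu inversion (PPh3, diisopropyl azodicarboxylate, 4-nitrobenzoic acid, THF) gives the cis 4-nitrobenzoate F4. Saponification (NaOH, MeOH/THF) gives the cis hydroxy silyl ether F5, and HCl in MeOH removes the silyl ether to give 14, which enters step 7 at its second stage.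

Step 11. What may go wrong: acid-promoted ionisation of the allylic C4 hydroxyl (epimerisation, methanolysis or elimination towards a 3,4-didehydro ring) may compete with the wanted ionisation at the side-chain carbinol. The fallback avoids acid, sets out from 20 and comes back at 29. Treatment of 20 with 1,1'-carbonyldiimidazole (CH2Cl2, rt) protects the cis-diol as (3aR,7aS)-6-[(1E)-3-hydroxy-3-methylpenta-1,4-dien-1-yl]-5,5,7-trimethyl-3a,4,5,7a-tetrahydro-1,3-benzodioxol-2-one F6. Ph2PCl and Et3N (THF, −20 °C → 50 °C) convert the tertiary alcohol into an allyl phosphinite that undergoes [2,3]-sigmatropic rearrangement to the allylic diphenylphosphine oxide F7. Horner–Wittig olefination of F7 with aldehyde 27 (NaN(SiMe3)2, THF, −78 °C → rt) gives the cyclic carbonate of the target F8, and K2CO3 in MeOH releases 29.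

Step 2. What may go wrong: the acetylide may deprotonate the vinylogous ester at its γ-carbon instead of adding, or 1,2-addition may be too slow at a carbonyl that is both deactivated and flanked by a quaternary carbon. The fallback builds the enone by a different bond-forming logic, sets out from 4 and comes back at 7. Lithium acetylide 5 (from 4 and n-BuLi) is added to commercial 2,2-dimethylcyclopentanone to give 2,2-dimethyl-1-[(triisopropylsilyl)ethynyl]cyclopentan-1-ol F9. Dehydration (POCl3, pyridine), which can only proceed towards the ring CH2, gives [(5,5-dimethylcyclopent-1-en-1-yl)ethynyl]triisopropylsilane F10. Allylic oxidation of its single allylic CH2 group (CrO3·3,5-dimethylpyrazole, CH2Cl2, −20 °C) gives 7.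

**Further compounds**
F1 | step 6 | tert-butyl{[(1R)-4,4-dimethyl-3-[(triisopropylsilyl)ethynyl]cyclopent-2-en-1-yl]oxy}dimethylsilane | CC(C)[Si](C(C)C)(C(C)C)C#CC1=C[C@H](O[Si](C)(C)C(C)(C)C)CC1(C)C
F2 | step 6 | tert-butyl{[(1R,2R,5S)-6,6-dibromo-4,4-dimethyl-5-[(triisopropylsilyl)ethynyl]bicyclo[3.1.0]hexan-2-yl]oxy}dimethylsilane (cyclopropane anti to the silyloxy group) | CC(C)[Si](C(C)C)(C(C)C)C#C[C@@]12C(C)(C)C[C@@H](O[Si](C)(C)C(C)(C)C)[C@@H]1C2(Br)Br
F3 | step 6 | (1S,6R)-2-bromo-6-[(tert-butyldimethylsilyl)oxy]-4,4-dimethyl-3-[(triisopropylsilyl)ethynyl]cyclohex-2-en-1-ol (trans) | CC(C)[Si](C(C)C)(C(C)C)C#CC1=C(Br)[C@@H](O)[C@H](O[Si](C)(C)C(C)(C)C)CC1(C)C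
F4 | step 6 | (1R,6R)-2-bromo-6-[(tert-butyldimethylsilyl)oxy]-4,4-dimethyl-3-[(triisopropylsilyl)ethynyl]cyclohex-2-en-1-yl 4-nitrobenzoate (cis) | CC(C)[Si](C(C)C)(C(C)C)C#CC1=C(Br)[C@H](OC(=O)c2ccc(cc2)[N+]([O-])=O)[C@H](O[Si](C)(C)C(C)(C)C)CC1(C)C
F5 | step 6 | (1R,6R)-2-bromo-6-[(tert-butyldimethylsilyl)oxy]-4,4-dimethyl-3-[(triisopropylsilyl)ethynyl]cyclohex-2-en-1-ol (cis) | CC(C)[Si](C(C)C)(C(C)C)C#CC1=C(Br)[C@H](O)[C@H](O[Si](C)(C)C(C)(C)C)CC1(C)C
F6 | step 11 | (3aR,7aS)-6-[(1E)-3-hydroxy-3-methylpenta-1,4-dien-1-yl]-5,5,7-trimethyl-3a,4,5,7a-tetrahydro-1,3-benzodioxol-2-one (both side-chain epimers) | C=CC(C)(O)/C=C/C1=C(C)[C@H](O2)[C@H](OC2=O)CC1(C)C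
F7 | step 11 | (3aR,7aS)-6-[(1E,3E)-5-(diphenylphosphoryl)-3-methylpenta-1,3-dien-1-yl]-5,5,7-trimethyl-3a,4,5,7a-tetrahydro-1,3-benzodioxol-2-one | O=P(c1ccccc1)(c1ccccc1)C/C=C(C)/C=C/C1=C(C)[C@H](O2)[C@H](OC2=O)CC1(C)C
F8 | step 11 | (3R,4S)-β,ψ-carotene-3,4-diyl carbonate (cyclic carbonate of 29) | CC(C)=CCC/C(C)=C/C=C/C(C)=C/C=C/C(C)=C/C=C/C=C(C)/C=C/C=C(C)/C=C/C1=C(C)[C@H](O2)[C@H](OC2=O)CC1(C)C
F9 | step 2 | 2,2-dimethyl-1-[(triisopropylsilyl)ethynyl]cyclopentan-1-ol (racemic) | CC(C)[Si](C(C)C)(C(C)C)C#CC1(O)CCCC1(C)C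
F10 | step 2 | [(5,5-dimethylcyclopent-1-en-1-yl)ethynyl]triisopropylsilane | CC(C)[Si](C(C)C)(C(C)C)C#CC1=CCCC1(C)C
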